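## Retrosynthetic overview

1. The oxonene is closed last by ring-closing metathesis at C6=C7 of 23. The C13 enone is unmasked from a silyl enol ether, and the C9 methallyl group comes from C-glycosylation of the lactol acetate 20.
2. Key step: the oxepane is closed by forming the C3–O16 bond, a 7-exo opening of the C3/C4 epoxide of 17 by the C16 silyl ether (inversion at C3, O4 released for the acetate).
3. The cyclohexene ring comes from an endo Diels–Alder reaction of epoxy butenolide 16 (the future tetrahydrofuran) with 2-silyloxy diene 6, setting C1, C10 and C14.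
4. 16 comes from propargyl alcohol (carbomagnesiation/allylation, Sharpless epoxidation for C3/C4, alkynylation for C2, Lindlar lactonisation); 6 comes from (S)-3-bromo-2-methylpropan-1-ol (C15).
5. Ring order: epoxide → butenolide → cyclohexene → oxepane → tetrahydrofuran completed at C9 → oxonene.

Assumption: positions are cited in cladiellin numbering (C1/C10 ring fusion, C2–O–C9 ether, C3–O–C16 ether, C4 acetate, C6=C7, C11=C12–C13=O), and the SMILES is read as (1R,2S,3S,4R,6Z,9S,10S,14R,15R).
Assumption: the (S,S)-ProPhenol/Me2Zn catalyst is taken to give Si-face addition in step 6; if its sense is the opposite, the (R,R)-ligand is used with no other change.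

## Route

Step 1
Reactants: 1 (S)-3-bromo-2-methylpropan-1-ol; 2 (E)-N-methoxy-N-methylbut-2-enamide
Product: 4 (R,E)-7-hydroxy-6-methylhept-2-en-4-one, via alkoxide Grignard reagent 3 (not isolated)
Conditions: i-PrMgCl (1.0 equiv), THF, −20 °C; Mg, THF, 45 °C; then 2, 0 °C; aq NH4Cl
Reagents that add atoms: none
Why: Weinreb ketone synthesis, in which the alkoxide-masked Grignard reagent (Normant type) adds once to the amide because the chelated tetrahedral intermediate blocks over-addition; C15 comes from the chiral pool and is not touched.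

Step 2
Reactants: 4 (R,E)-7-hydroxy-6-methylhept-2-en-4-one
Product: 6 triisopropyl{[(2E,4Z,6R)-6-methyl-7-(trimethylsilyloxy)hepta-2,4-dien-4-yl]oxy}silane, via trimethylsilyl ether enone 5 (not isolated)
Conditions: TMSCl, Et3N, CH2Cl2, 0 °C; then TIPSOTf, Et3N, 0 °C to rt
Reagents that add atoms: chlorotrimethylsilane C[Si](C)(C)Cl; triisopropylsilyl triflate CC(C)[Si](C(C)C)(C(C)C)OS(=O)(=O)C(F)(F)F
Why: O-silylation followed by soft enolisation (silyl triflate/amine) at the alpha' carbon gives the cross-conjugated 2-silyloxy diene as the (Z)-enol ether, so C15 sits "outside" on the diene; the labile trimethylsilyl ether keeps O16 as a latent nucleophile.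

Step 3
Reactants: 7 prop-2-yn-1-ol; 8 allyl bromide
Product: 10 (Z)-2-methylhexa-2,5-dien-1-ol, via alkenylmagnesium chelate 9 (not isolated)
Conditions: MeMgBr (2.5 equiv), CuI (10 mol %), THF, −10 °C to rt; then 8, 0 °C to rt
Reagents that add atoms: methylmagnesium bromide C[Mg]Br
Why: Copper-catalysed anti-carbomagnesiation of propargyl alcohol (Duboudin–Jousseaume) puts methyl on C2 and magnesium on C3 cis to the alkoxide in a five-membered chelate, and allylation with retention gives the (Z)-trisubstituted olefin.

Step 4
Reactants: 10 (Z)-2-methylhexa-2,5-dien-1-ol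
Product: 11 [(2S,3R)-2-methyl-3-(prop-2-en-1-yl)oxiran-2-yl]methanol
Conditions: Ti(O-i-Pr)4 (10 mol %), L-(+)-diethyl tartrate (12 mol %), t-BuOOH, 4 Å MS, CH2Cl2, −20 °C
Reagents that add atoms: tert-butyl hydroperoxide CC(C)(C)OO
Why: Sharpless asymmetric epoxidation of a primary allylic alcohol, where the L-(+)-tartrate complex delivers oxygen to the face that gives the (2S,3R)-epoxide (future C3 and C4) and the unactivated terminal alkene does not react.

Step 5
Reactants: 11 [(2S,3R)-2-methyl-3-(prop-2-en-1-yl)oxiran-2-yl]methanol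
Product: 12 (2R,3R)-2-methyl-3-(prop-2-en-1-yl)oxirane-2-carbaldehyde
Conditions: Dess–Martin periodinane, NaHCO3, CH2Cl2, 0 °C to rt
Reagents that add atoms: none
Why: Dess–Martin oxidation under buffered conditions; the alpha carbon is fully substituted, so the epoxy aldehyde cannot epimerise.

Step 6
Reactants: 12 (2R,3R)-2-methyl-3-(prop-2-en-1-yl)oxirane-2-carbaldehyde; 13 methyl propiolate
Product: 14 methyl (4S)-4-hydroxy-4-[(2S,3R)-2-methyl-3-(prop-2-en-1-yl)oxiran-2-yl]but-2-ynoate
Conditions: Me2Zn (3 equiv), (S,S)-ProPhenol (20 mol %), Ph3PO (40 mol %), PhMe, 4 °C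
Reagents that add atoms: none
Why: Zinc–ProPhenol (Trost) alkynylation with Si-face addition sets C2; the Felkin–Anh preference (attack anti to the epoxide C–O bond) leads to the same erythro isomer, so catalyst and substrate are matched.

Step 7
Reactants: 14 methyl (4S)-4-hydroxy-4-[(2S,3R)-2-methyl-3-(prop-2-en-1-yl)oxiran-2-yl]but-2-ynoate
Product: 16 (5S)-5-[(2R,3R)-2-methyl-3-(prop-2-en-1-yl)oxiran-2-yl]furan-2(5H)-one, via (Z)-hydroxy enoate 15 (not isolated)
Conditions: H2 (1 atm), Lindlar catalyst (Pd/CaCO3 poisoned with Pb(OAc)2), quinoline, EtOAc, rt; then SiO2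
Reagents that add atoms: none
Why: Lindlar semihydrogenation gives the (Z)-enoate, whose gamma-hydroxyl lactonises to the butenolide; the poisoned catalyst leaves the terminal alkene and the epoxide alone when the reaction is stopped at one equivalent of H2.

Step 8
Reactants: 16 (5S)-5-[(2R,3R)-2-methyl-3-(prop-2-en-1-yl)oxiran-2-yl]furan-2(5H)-one; 6 triisopropyl{[(2E,4Z,6R)-6-methyl-7-(trimethylsilyloxy)hepta-2,4-dien-4-yl]oxy}silane
Product: 17 endo Diels–Alder adduct (cis-fused C9 lactone with the C12=C13 triisopropylsilyl enol ether, C3/C4 epoxide and C16 trimethylsilyl ether)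
Conditions: PhMe, BHT (cat.), 130 °C, sealed tube
Reagents that add atoms: none
Why: Thermal Diels–Alder reaction in which the nucleophilic diene terminus C14 bonds to the butenolide beta carbon C1, anti to the bulky C2 substituent and endo (Alder rule), so C1, C10 and C14 (and the transient C11) are set with H1, H10 and H14 all cis and H2 trans to H1.

Step 9
Reactants: 17 endo Diels–Alder adduct
Product: 19 oxepane lactone with free C4 hydroxyl, via C4 trimethylsilyl ether 18 (not isolated)
Conditions: TMSOTf (5 mol %), 2,6-di-tert-butyl-4-methylpyridine (10 mol %), CH2Cl2, −78 to −40 °C; then citric acid, MeOH, 0 °C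
Reagents that add atoms: none
Why: Proposed new method: a catalytic silyl-relay cycloetherification in which TMSOTf silylates the epoxide oxygen, the oxygen of the C16 trimethylsilyl ether opens the silyloxiranium at the fully substituted C3 in a 7-exo mode with inversion (the 8-endo path at secondary C4 is disfavoured), and the resulting silyloxonium returns Me3Si+ to triflate, so the silyl group moves from O16 to O4 and the acid turns over; the closest known reactions are Lewis-acid-promoted hydroxy-epoxide cycloetherifications and silyl-triflate-catalysed Mukaiyama-type silyl transfer, and the aprotic conditions are chosen to spare the silyl enol ether.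

Step 10
Reactants: 19 oxepane lactone with free C4 hydroxyl
Product: 20 C9 lactol acetate with C4 acetate
Conditions: i-Bu2AlH (3.2 equiv), CH2Cl2, −78 °C; then pyridine, DMAP, Ac2O, −78 to 0 °C
Reagents that add atoms: acetic anhydride CC(=O)OC(C)=O
Why: Rychnovsky reductive acetylation, where reduction stops at the aluminium lactolate at −78 °C and in situ acetylation traps it while also acetylating the C4 alkoxide, which installs the acetate of the target.

Step 11
Reactants: 20 C9 lactol acetate with C4 acetate; 21 trimethyl(2-methylprop-2-en-1-yl)silane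
Product: 22 C9-methallyl tetrahydrofuran (2,9-cis) with C4 acetate and silyl enol ether
Conditions: 21 (3 equiv), TMSOTf (20 mol %), CH2Cl2, −78 °C
Reagents that add atoms: none
Why: Hosomi–Sakurai C-glycosylation in which the C9 oxocarbenium ion is attacked on the convex face of the cis-fused bicycle, anti to the cyclohexene ring, giving the 2,9-cis ether (C9 S).

Step 12
Reactants: 22 C9-methallyl tetrahydrofuran (2,9-cis) with C4 acetate and silyl enol ether
Product: 23 enone diene (ring-closing metathesis precursor)
Conditions: DDQ (1.5 equiv), 2,6-lutidine, CH2Cl2, 0 °C to rt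
Reagents that add atoms: none
Why: DDQ dehydrogenation of a silyl enol ether, where hydride abstraction from C11 gives the oxygen-stabilised allyl cation that loses the silyl group to form the C11=C12 enone; the C11 stereocentre is erased as intended.

Step 13
Reactants: 23 enone diene (ring-closing metathesis precursor)
Product: 24 target CNP0320560.1
Conditions: second-generation Hoveyda–Grubbs catalyst RuCl2(H2IMes)(=CH-C6H4-2-O-i-Pr) (10 mol %), PhMe (2 mM), 80 °C
Reagents that add atoms: none
Why: Ring-closing metathesis that initiates at the monosubstituted C6 olefin and closes onto the 1,1-disubstituted C7 olefin; the nine-membered ring allows only the (Z)-trisubstituted alkene.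

## Compound list

1 | (S)-3-bromo-2-methylpropan-1-ol | BrC[C@@H](C)CO | starting material
2 | (E)-N-methoxy-N-methylbut-2-enamide | C/C=C/C(=O)N(C)OC | starting material
3 | chloromagnesium (S)-3-(bromomagnesio)-2-methylpropan-1-olate (alkoxide Grignard reagent) | Br[Mg]C[C@@H](C)CO[Mg]Cl | intermediate
4 | (R,E)-7-hydroxy-6-methylhept-2-en-4-one | C/C=C/C(=O)C[C@@H](C)CO | intermediate
5 | (R,E)-6-methyl-7-(trimethylsilyloxy)hept-2-en-4-one | C/C=C/C(=O)C[C@@H](C)CO[Si](C)(C)C | intermediate
6 | triisopropyl{[(2E,4Z,6R)-6-methyl-7-(trimethylsilyloxy)hepta-2,4-dien-4-yl]oxy}silane | C/C=C/C(=C/[C@@H](C)CO[Si](C)(C)C)O[Si](C(C)C)(C(C)C)C(C)C | intermediate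
7 | prop-2-yn-1-ol | C#CCO | starting material
8 | allyl bromide | C=CCBr | starting material
9 | bromomagnesium (Z)-3-(bromomagnesio)-2-methylprop-2-en-1-olate (alkenylmagnesium chelate) | Br[Mg]/C=C(/C)CO[Mg]Br | intermediate
10 | (Z)-2-methylhexa-2,5-dien-1-ol | OC/C(C)=C\CC=C | intermediate
11 | [(2S,3R)-2-methyl-3-(prop-2-en-1-yl)oxiran-2-yl]methanol | OC[C@]1(C)O[C@@H]1CC=C | intermediate
12 | (2R,3R)-2-methyl-3-(prop-2-en-1-yl)oxirane-2-carbaldehyde | O=C[C@]1(C)O[C@@H]1CC=C | intermediate
13 | methyl propiolate | C#CC(=O)OC | starting material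
14 | methyl (4S)-4-hydroxy-4-[(2S,3R)-2-methyl-3-(prop-2-en-1-yl)oxiran-2-yl]but-2-ynoate | COC(=O)C#C[C@H](O)[C@]1(C)O[C@@H]1CC=C | intermediate
15 | methyl (2Z,4S)-4-hydroxy-4-[(2S,3R)-2-methyl-3-(prop-2-en-1-yl)oxiran-2-yl]but-2-enoate | COC(=O)/C=C\[C@H](O)[C@]1(C)O[C@@H]1CC=C | intermediate
16 | (5S)-5-[(2R,3R)-2-methyl-3-(prop-2-en-1-yl)oxiran-2-yl]furan-2(5H)-one | O=C1C=C[C@H](O1)[C@]1(C)O[C@@H]1CC=C | intermediate
17 | endo Diels–Alder adduct: cis-fused 3a,4,7,7a-tetrahydroisobenzofuran-1(3H)-one (C9 lactone) with the (2R,3R)-epoxide unit on C2, the (R)-1-(trimethylsilyloxy)propan-2-yl group on C14, the triisopropylsilyl enol ether at C12=C13 and a methyl on C11; H1, H10, H11 and H14 all cis, H2 trans to H1 | O=C1O[C@H]([C@]3(C)O[C@@H]3CC=C)[C@@H]2[C@H]1[C@H](C)C=C(O[Si](C(C)C)(C(C)C)C(C)C)[C@@H]2[C@@H](C)CO[Si](C)(C)C | intermediate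
18 | oxepane lactone with C4 trimethylsilyl ether: C3–O–C16 ring closed, C3 and C4 as in the target, C4 allyl group, C9 lactone, C12=C13 silyl enol ether | C[Si](C)(C)O[C@H](CC=C)[C@]1(C)OC[C@H](C)[C@H]2C(O[Si](C(C)C)(C(C)C)C(C)C)=C[C@@H](C)[C@H]3C(=O)O[C@H]1[C@@H]23 | intermediate
19 | oxepane lactone with free C4 hydroxyl (as 18, C4–OH) | O[C@H](CC=C)[C@]1(C)OC[C@H](C)[C@H]2C(O[Si](C(C)C)(C(C)C)C(C)C)=C[C@@H](C)[C@H]3C(=O)O[C@H]1[C@@H]23 | intermediate
20 | C9 lactol acetate (anomer mixture) with C4 acetate, oxepane and silyl enol ether as in 19 | CC(=O)O[C@H](CC=C)[C@]1(C)OC[C@H](C)[C@H]2C(O[Si](C(C)C)(C(C)C)C(C)C)=C[C@@H](C)[C@H]3C(OC(C)=O)O[C@H]1[C@@H]23 | intermediate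
21 | trimethyl(2-methylprop-2-en-1-yl)silane (methallyltrimethylsilane) | C=C(C)C[Si](C)(C)C | starting material
22 | C9-methallyl tetrahydrofuran (C9 S, 2,9-cis) with C4 acetate, C4 allyl group, oxepane and C12=C13 silyl enol ether | CC(=O)O[C@H](CC=C)[C@]1(C)OC[C@H](C)[C@H]2C(O[Si](C(C)C)(C(C)C)C(C)C)=C[C@@H](C)[C@H]3[C@H](CC(C)=C)O[C@H]1[C@@H]23 | intermediate
23 | enone diene: as 22 with the C11=C12–C13=O enone; all stereocentres as in the target | CC(=O)O[C@H](CC=C)[C@]1(C)OC[C@H](C)[C@H]2C(=O)C=C(C)[C@H]3[C@H](CC(C)=C)O[C@H]1[C@@H]23 | intermediate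
24 | target CNP0320560.1: (1R,2S,3S,4R,6Z,9S,10S,14R,15R)-4-acetoxy tetracycle with 2,9- and 3,16-ether bridges and the 11-en-13-one | CC(=O)O[C@@H]1C/C=C(/C)C[C@@H]2O[C@H]3[C@@H]4[C@H]2C(C)=CC(=O)[C@@H]4[C@@H](C)CO[C@@]13C | target

## Step count and risks

Total steps: 13. Longest linear sequence: 11 steps (steps 3 to 13, from prop-2-yn-1-ol); the diene branch is 2 steps.

Steps most likely to fail:

**Step 9 (proposed new step).** The silyloxiranium may rearrange (hydride shift to a ketone) faster than the seven-membered ring closes, or the silyl enol ether may be lost. The fallback uses known chemistry and sets out from 17. Catalytic HClO4 in THF/H2O at 0 °C removes the trimethylsilyl ether and hydrolyses the trisubstituted epoxide by attack of water at tertiary C3 with inversion, giving the C3,C4,C16-triol lactone F3. Treating it with Tf2O and 2,6-lutidine in CH2Cl2 at −78 to 0 °C forms the primary C16 triflate, which the tertiary C3 hydroxyl displaces. This forms the C16–O bond with retention at C3, the way this oxepane has been closed in briarellin and asbestinin work, and returns to the route at 19.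

**Step 8 (Diels–Alder).** The butenolide is a sluggish dienophile, the endo/exo ratio with an acyclic diene may be modest, and the C15 stereocentre on the diene may slightly favour the exo approach. The fallback replaces the pericyclic step by an anionic double Michael annulation and sets out from 4. TMSOTf and Et3N give the bis(trimethylsilyl) dienol ether F1. MeLi in THF at 0 °C cleaves only the enol silyl ether to give the lithium (Z)-dienolate F2. This adds to 16 at −78 °C (Michael addition at C1 anti to the C2 substituent, then ring closure of the lactone enolate onto C11), and the resulting ketone enolate is trapped with TIPSOTf, returning to the route at 17.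

**Step 11 (C9 configuration).** The quaternary C3 group sits on the same face as the incoming silane, so attack could switch to the concave face and give the 2,9-trans ether. The fallback reverses the order in which carbon and hydrogen are delivered to C9 and sets out from 19. Methallylmagnesium chloride (3 equiv, THF, −78 °C) adds to the lactone to give the hemiketal F4. Et3SiH and TMSOTf in CH2Cl2 at −78 °C reduce its oxocarbenium ion, so hydride now takes the face the silane would have taken and the methallyl group ends on the other one, giving the C4 alcohol F5 with the C9 configuration opposite to that of the direct allylation. Acetylation (Ac2O, pyridine, DMAP) returns to the route at 22.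

Further compounds
F1 | step 8 | trimethyl{[(2E,4Z,6R)-6-methyl-7-(trimethylsilyloxy)hepta-2,4-dien-4-yl]oxy}silane | C/C=C/C(=C/[C@@H](C)CO[Si](C)(C)C)O[Si](C)(C)C
F2 | step 8 | lithium (2E,4Z,6R)-6-methyl-7-(trimethylsilyloxy)hepta-2,4-dien-4-olate | C/C=C/C(=C/[C@@H](C)CO[Si](C)(C)C)O[Li]
F3 | step 9 | C3,C4,C16-triol lactone (C3 hydroxyl with the target C3 configuration, C12=C13 triisopropylsilyl enol ether retained) | O[C@H](CC=C)[C@](C)(O)[C@H]1OC(=O)[C@@H]2[C@H](C)C=C(O[Si](C(C)C)(C(C)C)C(C)C)[C@H]([C@@H](C)CO)[C@H]12
F4 | step 11 | C9 methallyl hemiketal of 19 (anomer mixture) | O[C@H](CC=C)[C@]1(C)OC[C@H](C)[C@H]2C(O[Si](C(C)C)(C(C)C)C(C)C)=C[C@@H](C)[C@H]3C(O)(CC(C)=C)O[C@H]1[C@@H]23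
F5 | step 11 | C9-methallyl tetrahydrofuran with free C4 hydroxyl (C9 S) | O[C@H](CC=C)[C@]1(C)OC[C@H](C)[C@H]2C(O[Si](C(C)C)(C(C)C)C(C)C)=C[C@@H](C)[C@H]3[C@H](CC(C)=C)O[C@H]1[C@@H]23
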